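Ring atoms are numbered C1 (side chain), C2 (methylene), C3 (allylic CHBr), C4, C5 (neopentyl CHBr), C6 (CMe2). Since the quaternary C6 lies between the stereogenic C1 and C5, with C3 opposite, the carbocycle maps onto achiral 4,4-dimethylcyclohexa-2,5-dienone (C3 = carbonyl, C1 and C5 = β carbons). Everything rests on cutting the C1–side-chain bond: one copper/phosphoramidite-catalysed 1,4-addition of a citramalate-derived dialkylzinc breaks the symmetry, sets C1, delivers the complete masked side chain and, after silylation, leaves a dienol ether for C2 alkylation and an enone for the C5 and C3 heteroatoms. Its precursors are the flat dienone and a 2-iodoethyl dioxolanone.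

Key step: step 5

Assumption: the (S,R,R)-phosphoramidite (from (S)-BINOL and bis[(R)-1-phenylethyl]amine) is taken to select the enone face in the same sense as in its additions to cyclohex-2-enone, which corresponds to the (R)-configured C1 of 9; if a trial with Et2Zn showed the opposite sense, the mirror-image ligand would be used.

Step 1
Reactants: 1 4,4-dimethylcyclohex-2-en-1-one
Product: 2 4,4-dimethylcyclohexa-2,5-dien-1-one
Conditions: DDQ (1.5 equiv), 1,4-dioxane, reflux
Reagents that add atoms: none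
Why: quinone dehydrogenation of an enone at its α',β' positions gives the cross-conjugated dienone, and the quaternary carbon makes aromatization impossible.

Step 2
Reactants: 3 (S)-citramalic acid
Product: 4 2-[(4S)-2,2,4-trimethyl-5-oxo-1,3-dioxolan-4-yl]acetic acid
Conditions: 2,2-dimethoxypropane, TsOH·H2O (cat.), CH2Cl2, rt
Reagents that add atoms: 2,2-dimethoxypropane COC(C)(C)OC
Why: acid-catalysed transacetalization closes the five-membered dioxolanone on the α-hydroxy acid unit in preference to the six-membered alternative, leaving the distal carboxyl free and the stereocentre untouched.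

Step 3
Reactants: 4 2-[(4S)-2,2,4-trimethyl-5-oxo-1,3-dioxolan-4-yl]acetic acid
Product: 5 (5S)-5-(2-hydroxyethyl)-2,2,5-trimethyl-1,3-dioxolan-4-one
Conditions: BH3·SMe2 (1.3 equiv), THF, 0 °C → rt; MeOH quench; used at once
Reagents that add atoms: none
Why: borane reduces a free carboxylic acid (through its acyloxyborane) far faster than the hindered lactone carbonyl, a chemoselective reduction.

Step 4
Reactants: 5 (5S)-5-(2-hydroxyethyl)-2,2,5-trimethyl-1,3-dioxolan-4-one
Product: 6 (5S)-5-(2-iodoethyl)-2,2,5-trimethyl-1,3-dioxolan-4-one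
Conditions: PPh3, N-iodosuccinimide, CH2Cl2, 0 °C
Reagents that add atoms: N-iodosuccinimide O=C1CCC(=O)N1I
Why: Appel-type iodination of the primary alcohol through an alkoxyphosphonium ion proceeds under near-neutral conditions that spare the acetal-lactone and forestall translactonization of 5.

Step 5
Reactants: 6 (5S)-5-(2-iodoethyl)-2,2,5-trimethyl-1,3-dioxolan-4-one; 2 4,4-dimethylcyclohexa-2,5-dien-1-one
Product: 9 trimethyl{[(3R)-4,4-dimethyl-3-{2-[(4S)-2,2,4-trimethyl-5-oxo-1,3-dioxolan-4-yl]ethyl}cyclohexa-1,5-dien-1-yl]oxy}silane, via bis-alkylzinc 7 (not isolated), via zinc dienolate 8 (not isolated)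
Conditions: 6 (2.4 equiv), Et2Zn (neat, 5 equiv), CuI (0.3 mol %), 50 °C, then volatiles off in vacuo; Cu(OTf)2 (3 mol %), (S,R,R)-phosphoramidite (6 mol %), 2 (1.0 equiv), toluene, −30 °C; TMSOTf (1.5 equiv), −30 → 0 °C; filtration through Et3N-deactivated silica
Reagents that add atoms: trimethylsilyl triflate C[Si](C)(C)OS(=O)(=O)C(F)(F)F; diethylzinc CC[Zn]CC (zinc of 7 and 8 only)
Why: Iodine–zinc exchange turns 6 into dialkylzinc 7; Cu(OTf)2 is reduced in situ to a monovalent copper phosphoramidite complex that accepts an alkyl group from 7, binds one enone π face of flat 2, adds at the β carbon to give a trivalent copper alkyl enolate and reductively eliminates, forging the C1–CH2 bond and leaving alkylzinc dienolate 8, which TMSOTf silylates on oxygen. The closest known reaction type is the copper/phosphoramidite-catalysed enantioselective 1,4-addition of dialkylzincs to 4,4-disubstituted cyclohexa-2,5-dienones followed by silyl trapping of the zinc enolate. No ring is closed, the carbocycle being bought intact. The one new stereocentre, C1, is set by the chiral ligand on copper alone, the (S)-carbinol centre four bonds away being a spectator. The step needs selection between the two enone units and their enantiotopic faces and a single addition; the mirror symmetry and planarity of 2 reduce the first to π-face recognition, the quaternary C6 rules out aromatization, and storage of the adduct as a dienolate shuts off a second addition.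

Step 6
Reactants: 9 trimethyl{[(3R)-4,4-dimethyl-3-{2-[(4S)-2,2,4-trimethyl-5-oxo-1,3-dioxolan-4-yl]ethyl}cyclohexa-1,5-dien-1-yl]oxy}silane; 10 chloromethyl phenyl sulfide
Product: 11 (5R,6R)-4,4-dimethyl-6-[(phenylsulfanyl)methyl]-5-{2-[(4S)-2,2,4-trimethyl-5-oxo-1,3-dioxolan-4-yl]ethyl}cyclohex-2-en-1-one (CH2SPh trans to the chain)
Conditions: 10 (1.2 equiv), ZnBr2 (10 mol %), CH2Cl2, 0 °C → rt
Reagents that add atoms: none
Why: the mild Lewis acid ionizes the α-chloro sulfide to a thionium ion that is captured at C2, the only nucleophilic terminus of the 2-silyloxydiene, anti to the C1 chain (Mukaiyama-type α-phenylthiomethylation of a silyl enol ether), and loss of TMSCl returns the C3 ketone conjugated to C4=C5; the C2 centre is temporary and ZnBr2 spares the dioxolanone.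

Step 7
Reactants: 11 (5R,6R)-4,4-dimethyl-6-[(phenylsulfanyl)methyl]-5-{2-[(4S)-2,2,4-trimethyl-5-oxo-1,3-dioxolan-4-yl]ethyl}cyclohex-2-en-1-one
Product: 12 (2R,3R,5R)-5-bromo-4,4-dimethyl-2-[(phenylsulfanyl)methyl]-3-{2-[(4S)-2,2,4-trimethyl-5-oxo-1,3-dioxolan-4-yl]ethyl}cyclohexan-1-one (Br trans to the chain)
Conditions: anhydrous HBr (3 equiv, CH2Cl2 solution), CH2Cl2, −40 °C; cold pH 7 buffer wash; used crude
Reagents that add atoms: hydrogen bromide Br
Why: conjugate hydrobromination of the enone, in which bromide attacks C5 of the protonated enone axially through a chair-like transition state anti to the equatorial C1 chain (the trans sense of additions to 5-substituted cyclohexenones); reversibility favours the same axial bromide, which has one gauche methyl contact instead of two, so the neopentyl C–Br bond is made by addition, not substitution.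

Step 8
Reactants: 12 (2R,3R,5R)-5-bromo-4,4-dimethyl-2-[(phenylsulfanyl)methyl]-3-{2-[(4S)-2,2,4-trimethyl-5-oxo-1,3-dioxolan-4-yl]ethyl}cyclohexan-1-one
Product: 13 (1S,2R,3R,5R)-5-bromo-4,4-dimethyl-2-[(phenylsulfanyl)methyl]-3-{2-[(4S)-2,2,4-trimethyl-5-oxo-1,3-dioxolan-4-yl]ethyl}cyclohexan-1-ol (OH axial, cis to Br)
Conditions: LiBH(s-Bu)3 (L-Selectride, 1.1 equiv), THF, −78 °C; H2O quench
Reagents that add atoms: none
Why: diastereoselective ketone reduction in which the bulky borohydride enters equatorially because the axial path to C3 is shielded by the syn-axial C5 bromide (the chair is locked by the equatorial C1 and C2 groups), giving the axial alcohol; lactone, sulfide and bromide are inert at −78 °C and the non-basic hydride does not trigger loss of HBr.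

Step 9
Reactants: 13 (1S,2R,3R,5R)-5-bromo-4,4-dimethyl-2-[(phenylsulfanyl)methyl]-3-{2-[(4S)-2,2,4-trimethyl-5-oxo-1,3-dioxolan-4-yl]ethyl}cyclohexan-1-ol
Product: 14 (1S,2R,3R,5R)-2-[(benzenesulfinyl)methyl]-5-bromo-4,4-dimethyl-3-{2-[(4S)-2,2,4-trimethyl-5-oxo-1,3-dioxolan-4-yl]ethyl}cyclohexan-1-ol (both sulfur epimers)
Conditions: mCPBA (1.0 equiv), CH2Cl2, −78 °C
Reagents that add atoms: 3-chloroperbenzoic acid O=C(OO)c1cccc(Cl)c1
Why: one equivalent of peracid at low temperature oxidizes the sulfide selectively to the sulfoxide, at a stage where the molecule holds no alkene.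

Step 10
Reactants: 14 (1S,2R,3R,5R)-2-[(benzenesulfinyl)methyl]-5-bromo-4,4-dimethyl-3-{2-[(4S)-2,2,4-trimethyl-5-oxo-1,3-dioxolan-4-yl]ethyl}cyclohexan-1-ol
Product: 15 (1S,3R,5R)-5-bromo-4,4-dimethyl-2-methylidene-3-{2-[(4S)-2,2,4-trimethyl-5-oxo-1,3-dioxolan-4-yl]ethyl}cyclohexan-1-ol
Conditions: toluene, CaCO3, 110 °C
Reagents that add atoms: none
Why: thermal syn elimination of the sulfoxide, for which the only β-hydrogen sits on C2, so the exocyclic C2=CH2 is the sole possible alkene and the temporary C2 centre disappears.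

Step 11
Reactants: 15 (1S,3R,5R)-5-bromo-4,4-dimethyl-2-methylidene-3-{2-[(4S)-2,2,4-trimethyl-5-oxo-1,3-dioxolan-4-yl]ethyl}cyclohexan-1-ol
Product: 16 (1S,3R,5R)-5-bromo-3-{2-[(4S)-5-hydroxy-2,2,4-trimethyl-1,3-dioxolan-4-yl]ethyl}-4,4-dimethyl-2-methylidenecyclohexan-1-ol (lactol, both anomers)
Conditions: i-Bu2AlH (2.3 equiv), CH2Cl2, −78 °C; aq. potassium sodium tartrate
Reagents that add atoms: none
Why: partial reduction of a lactone to its lactol, the tetrahedral aluminium alkoxide persisting at −78 °C until work-up, with one further equivalent of hydride consumed by the free hydroxyl.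

Step 12
Reactants: 16 (1S,3R,5R)-5-bromo-3-{2-[(4S)-5-hydroxy-2,2,4-trimethyl-1,3-dioxolan-4-yl]ethyl}-4,4-dimethyl-2-methylidenecyclohexan-1-ol; 17 methyltriphenylphosphonium bromide
Product: 20 (1S,3R,5R)-5-bromo-3-[(3S)-3-hydroxy-3-methylpent-4-en-1-yl]-4,4-dimethyl-2-methylidenecyclohexan-1-ol, via methylenetriphenylphosphorane 18 (not isolated), via hydroxy aldehyde 19 (not isolated)
Conditions: 17 (5 equiv), KOt-Bu (5 equiv), THF, 0 °C; then 16, 0 °C → rt
Reagents that add atoms: none
Why: Wittig methylenation of a lactol with excess ylide, in which base opens the hemiacetal, acetone is expelled and aldehyde 19, which has no α-hydrogen and cannot epimerize, is olefinated; the C3 alkoxide is syn to the C5 bromide and so cannot displace it.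

Step 13
Reactants: 20 (1S,3R,5R)-5-bromo-3-[(3S)-3-hydroxy-3-methylpent-4-en-1-yl]-4,4-dimethyl-2-methylidenecyclohexan-1-ol
Product: 22 (3S)-5-[(1S,3R,5R)-3,5-dibromo-2,2-dimethyl-6-methylidenecyclohexyl]-3-methylpent-1-en-3-ol, via allylic mesylate 21 (not isolated)
Conditions: Ms2O (1.1 equiv), Et3N, THF, −40 °C; then LiBr (2 equiv), −40 → 0 °C; quenched cold
Reagents that add atoms: lithium bromide [Li+].[Br-]; methanesulfonic anhydride CS(=O)(=O)OS(C)(=O)=O (sulfonyl group of 21 only)
Why: the secondary allylic hydroxyl is sulfonylated much faster than the hindered tertiary one and bromide displaces the allylic mesylate by SN2 with inversion, turning the C3 oxygen that was syn to the C5 bromide into a bromide cis to the C1 chain; chloride-free activation and a small excess of LiBr limit halide scrambling.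

Compound list
1 | 4,4-dimethylcyclohex-2-en-1-one | CC1(C)CCC(=O)C=C1 | starting material
2 | 4,4-dimethylcyclohexa-2,5-dien-1-one | CC1(C)C=CC(=O)C=C1 | intermediate
3 | (S)-citramalic acid, (2S)-2-hydroxy-2-methylbutanedioic acid | O=C(O)[C@@](C)(O)CC(=O)O | starting material
4 | 2-[(4S)-2,2,4-trimethyl-5-oxo-1,3-dioxolan-4-yl]acetic acid | O=C1OC(C)(C)O[C@@]1(C)CC(=O)O | intermediate
5 | (5S)-5-(2-hydroxyethyl)-2,2,5-trimethyl-1,3-dioxolan-4-one | O=C1OC(C)(C)O[C@@]1(C)CCO | intermediate
6 | (5S)-5-(2-iodoethyl)-2,2,5-trimethyl-1,3-dioxolan-4-one | O=C1OC(C)(C)O[C@@]1(C)CCI | intermediate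
7 | bis{2-[(4S)-2,2,4-trimethyl-5-oxo-1,3-dioxolan-4-yl]ethyl}zinc | O=C1OC(C)(C)O[C@@]1(C)CC[Zn]CC[C@]1(C)OC(C)(C)OC1=O | intermediate
8 | alkylzinc dienolate of the 1,4-adduct, (3R) at the ring, zinc bound to the dienolate oxygen and to one remaining side-chain alkyl | O=C1OC(C)(C)O[C@@]1(C)CC[C@@H]2C=C(O[Zn]CC[C@]3(C)OC(C)(C)OC3=O)C=CC2(C)C | intermediate
9 | trimethyl{[(3R)-4,4-dimethyl-3-{2-[(4S)-2,2,4-trimethyl-5-oxo-1,3-dioxolan-4-yl]ethyl}cyclohexa-1,5-dien-1-yl]oxy}silane | O=C1OC(C)(C)O[C@@]1(C)CC[C@@H]2C=C(O[Si](C)(C)C)C=CC2(C)C | intermediate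
10 | chloromethyl phenyl sulfide | ClCSc1ccccc1 | starting material
11 | (5R,6R)-4,4-dimethyl-6-[(phenylsulfanyl)methyl]-5-{2-[(4S)-2,2,4-trimethyl-5-oxo-1,3-dioxolan-4-yl]ethyl}cyclohex-2-en-1-one | O=C1OC(C)(C)O[C@@]1(C)CC[C@@H]2[C@@H](CSc3ccccc3)C(=O)C=CC2(C)C | intermediate
12 | (2R,3R,5R)-5-bromo-4,4-dimethyl-2-[(phenylsulfanyl)methyl]-3-{2-[(4S)-2,2,4-trimethyl-5-oxo-1,3-dioxolan-4-yl]ethyl}cyclohexan-1-one | O=C1OC(C)(C)O[C@@]1(C)CC[C@@H]2[C@@H](CSc3ccccc3)C(=O)C[C@@H](Br)C2(C)C | intermediate
13 | (1S,2R,3R,5R)-5-bromo-4,4-dimethyl-2-[(phenylsulfanyl)methyl]-3-{2-[(4S)-2,2,4-trimethyl-5-oxo-1,3-dioxolan-4-yl]ethyl}cyclohexan-1-ol | O=C1OC(C)(C)O[C@@]1(C)CC[C@@H]2[C@@H](CSc3ccccc3)[C@@H](O)C[C@@H](Br)C2(C)C | intermediate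
14 | (1S,2R,3R,5R)-2-[(benzenesulfinyl)methyl]-5-bromo-4,4-dimethyl-3-{2-[(4S)-2,2,4-trimethyl-5-oxo-1,3-dioxolan-4-yl]ethyl}cyclohexan-1-ol, sulfur epimers | O=C1OC(C)(C)O[C@@]1(C)CC[C@@H]2[C@@H](CS(=O)c3ccccc3)[C@@H](O)C[C@@H](Br)C2(C)C | intermediate
15 | (1S,3R,5R)-5-bromo-4,4-dimethyl-2-methylidene-3-{2-[(4S)-2,2,4-trimethyl-5-oxo-1,3-dioxolan-4-yl]ethyl}cyclohexan-1-ol | O=C1OC(C)(C)O[C@@]1(C)CC[C@@H]2C(=C)[C@@H](O)C[C@@H](Br)C2(C)C | intermediate
16 | (1S,3R,5R)-5-bromo-3-{2-[(4S)-5-hydroxy-2,2,4-trimethyl-1,3-dioxolan-4-yl]ethyl}-4,4-dimethyl-2-methylidenecyclohexan-1-ol, anomers | OC1OC(C)(C)O[C@@]1(C)CC[C@@H]2C(=C)[C@@H](O)C[C@@H](Br)C2(C)C | intermediate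
17 | methyltriphenylphosphonium bromide | C[P+](c1ccccc1)(c1ccccc1)c1ccccc1.[Br-] | starting material
18 | methylenetriphenylphosphorane | C=P(c1ccccc1)(c1ccccc1)c1ccccc1 | intermediate
19 | (2S)-4-[(1R,3R,5S)-3-bromo-5-hydroxy-2,2-dimethyl-6-methylidenecyclohexyl]-2-hydroxy-2-methylbutanal | O=C[C@@](C)(O)CC[C@@H]1C(=C)[C@@H](O)C[C@@H](Br)C1(C)C | intermediate
20 | (1S,3R,5R)-5-bromo-3-[(3S)-3-hydroxy-3-methylpent-4-en-1-yl]-4,4-dimethyl-2-methylidenecyclohexan-1-ol | C=C[C@@](C)(O)CC[C@@H]1C(=C)[C@@H](O)C[C@@H](Br)C1(C)C | intermediate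
21 | (1S,3R,5R)-5-bromo-3-[(3S)-3-hydroxy-3-methylpent-4-en-1-yl]-4,4-dimethyl-2-methylidenecyclohexyl methanesulfonate | C=C[C@@](C)(O)CC[C@@H]1C(=C)[C@@H](OS(C)(=O)=O)C[C@@H](Br)C1(C)C | intermediate
22 | (3S)-5-[(1S,3R,5R)-3,5-dibromo-2,2-dimethyl-6-methylidenecyclohexyl]-3-methylpent-1-en-3-ol | C=C[C@@](C)(O)CC[C@@H]1C(=C)[C@H](Br)C[C@@H](Br)C1(C)C | target

Total step count: 13. Longest linear sequence: 12 steps (steps 2 to 13, from (S)-citramalic acid); the dienone branch is one step.

Steps most likely to fail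

Step 5. What may go wrong is slow transfer of the lactone-bearing alkyl group after incomplete iodine–zinc exchange, or weak discrimination between the enantiotopic enone faces. The fallback sets out from 6 and comes back at 11, and it gives up catalyst control for separation of diastereomers. Zinc dust activated by LiCl in THF would insert into 6 to give the alkylzinc iodide F1, which would be added to 2 under CuBr·SMe2 (5 mol %) and TMSCl without a chiral ligand. This should give 9 together with its C1 epimer F2. The mixture would be taken through step 6, and enone 11 would be separated by preparative HPLC from its (5S,6S) isomer F3; the two are diastereomers because of the fixed (S)-carbinol centre.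

Step 7. What may go wrong is reversal of the hydrobromination (loss of HBr) during isolation, or a poor facial preference of the bromide. The fallback sets out from 11 and comes back at 12. Silyl-assisted 1,4-bromination with TMSBr in CH2Cl2 at −78 °C would give the β-bromo silyl enol ether F4, which carries no enolizable ketone and can be purified and stored. Brief treatment with AcOH in wet THF at 0 °C would release 12 immediately before the reduction of step 8.

Step 13. What may go wrong is allylic transposition by attack of bromide at the exocyclic methylene, ionization of the allylic sulfonate with loss of configuration, or sulfonylation of the tertiary alcohol. The fallback sets out from 20 and comes back at 22. Appel deoxybromination (PPh3, CBr4, 2,6-lutidine, CH2Cl2, −20 °C) would pass through the alkoxyphosphonium bromide F5, which should collapse within its ion pair with inversion. This needs no free bromide salt and should leave the hindered tertiary alcohol untouched.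

Further compounds
F1 | step 5 | iodo{2-[(4S)-2,2,4-trimethyl-5-oxo-1,3-dioxolan-4-yl]ethyl}zinc | O=C1OC(C)(C)O[C@@]1(C)CC[Zn]I
F2 | step 5 | trimethyl{[(3S)-4,4-dimethyl-3-{2-[(4S)-2,2,4-trimethyl-5-oxo-1,3-dioxolan-4-yl]ethyl}cyclohexa-1,5-dien-1-yl]oxy}silane (C1 epimer of 9) | O=C1OC(C)(C)O[C@@]1(C)CC[C@H]2C=C(O[Si](C)(C)C)C=CC2(C)C
F3 | step 5 | (5S,6S)-4,4-dimethyl-6-[(phenylsulfanyl)methyl]-5-{2-[(4S)-2,2,4-trimethyl-5-oxo-1,3-dioxolan-4-yl]ethyl}cyclohex-2-en-1-one | O=C1OC(C)(C)O[C@@]1(C)CC[C@H]2[C@H](CSc3ccccc3)C(=O)C=CC2(C)C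
F4 | step 7 | {[(3R,5R,6R)-3-bromo-4,4-dimethyl-6-[(phenylsulfanyl)methyl]-5-{2-[(4S)-2,2,4-trimethyl-5-oxo-1,3-dioxolan-4-yl]ethyl}cyclohex-1-en-1-yl]oxy}trimethylsilane | O=C1OC(C)(C)O[C@@]1(C)CC[C@@H]2[C@@H](CSc3ccccc3)C(O[Si](C)(C)C)=C[C@@H](Br)C2(C)C
F5 | step 13 | {[(1S,3R,5R)-5-bromo-3-[(3S)-3-hydroxy-3-methylpent-4-en-1-yl]-4,4-dimethyl-2-methylidenecyclohexyl]oxy}triphenylphosphonium bromide | C=C[C@@](C)(O)CC[C@@H]1C(=C)[C@@H](O[P+](c2ccccc2)(c2ccccc2)c2ccccc2)C[C@@H](Br)C1(C)C.[Br-]
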